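**Retrosynthetic overview**
1. Locants (tricyclo[5.4.0.0(2,8)]undecane numbering): ring A = C1, C11(=O), C10=C9(Me), C8, C2; cyclobutane = C1, C2, C8, C7(Me); seven-membered ring = C2, C3(Me2), C4(OH), C5(O-angeloyl), C6(O-acyl), C7 plus C1 or C8.
2. End game: angelate by SN2 opening of a C4–C5 epoxide (the trans C4–OH falls out), C6 ester on a CBS-derived carbinol, ring A enone by oxidation at C11 and dehydrogenation to C9=C10.
3. Key disconnection: C1–C7 (closes the cyclobutane) and C5–C6 (closes the seven-membered ring) are made together by a base-triggered anion relay on a monocyclic epoxy nitrile.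
4. Enabling feature: C7 is quaternary, 1,3 to C1 across ring A, and carries C6 at the carboxyl level. A C6 nitrile first makes C7 the nucleophile that opens a C1–C11 oxirane (leaving on C11 the oxygen of the enone), then serves as the electrophile for C5, the α-carbon of a masked C4 ketone.
5. Ring order: ring A by Diels–Alder reaction (sets C2/C8 cis), then cyclobutane and seven-membered ring in step 9.

Key step: step 9

Remark: the acyl groups are read as (2Z)-2-methylbut-2-enoate (angelate) and (2R)-2-methylbutanoate; the nitrile-bearing carbon of 10–13 is an epimeric mixture, which is harmless because it becomes a planar carbanion in step 9.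

**Step 1**
Reactants: 1 ethyl 2,2-dimethyl-3-oxobutanoate; 2 ethylene glycol
Product: 3 ethyl 2-methyl-2-(2-methyl-1,3-dioxolan-2-yl)propanoate
Conditions: TsOH (cat.), toluene, reflux, Dean–Stark
Reagents that add atoms: none
Why: Acid-catalysed ketalisation masks the ketone so that the following steps address only the ester carbon and, later, the ring acetyl group; no stereocentre is formed.

**Step 2**
Reactants: 3 ethyl 2-methyl-2-(2-methyl-1,3-dioxolan-2-yl)propanoate
Product: 4 2-methyl-2-(2-methyl-1,3-dioxolan-2-yl)propanal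
Conditions: i-Bu2AlH (1.1 equiv), CH2Cl2, −78 °C; Rochelle salt work-up
Reagents that add atoms: none
Why: Low-temperature i-Bu2AlH half-reduction of the hindered, non-enolisable ester should stop at the aldehyde because the tetrahedral aluminium hemiacetal survives at −78 °C; no stereocentre.

**Step 3**
Reactants: 4 2-methyl-2-(2-methyl-1,3-dioxolan-2-yl)propanal; 5 diethyl allylphosphonate
Product: 6 2-methyl-2-[(3E)-2-methylhexa-3,5-dien-2-yl]-1,3-dioxolane
Conditions: n-BuLi, THF, −78 °C; then HMPA, −78 → 25 °C
Reagents that add atoms: none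
Why: Horner–Wadsworth–Emmons-type olefination with the lithiated allylphosphonate turns the neopentylic aldehyde into the 1-substituted butadiene; the E isomer should dominate for this bulky aldehyde and is the only one that can reach the s-cis geometry needed in step 4.

**Step 4**
Reactants: 6 2-methyl-2-[(3E)-2-methylhexa-3,5-dien-2-yl]-1,3-dioxolane; 7 (E)-pent-3-en-2-one
Product: 8 1-{6-methyl-2-[2-(2-methyl-1,3-dioxolan-2-yl)propan-2-yl]cyclohex-3-en-1-yl}ethan-1-one (acetyl cis to the C2 side chain and trans to the C6 methyl; single enantiomer)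
Conditions: B-o-tolyl-oxazaborolidinium triflimide (from the diphenylprolinol o-tolylboronate and HNTf2, 20 mol %; used as whichever enantiomer delivers 8), CH2Cl2, −78 → −20 °C
Reagents that add atoms: none
Why: Lewis-acid-catalysed Diels–Alder reaction: ortho regiochemistry joins the substituted diene terminus to the acetyl-bearing carbon, the endo rule places acetyl cis to the tert-alkyl group (future C8/C2 cis), the E dienophile places methyl trans to acetyl, and the chiral catalyst selects the enone face and so the absolute configuration.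

**Step 5**
Reactants: 8 Diels–Alder ketone; 9 p-toluenesulfonylmethyl isocyanide (TosMIC)
Product: 10 2-{6-methyl-2-[2-(2-methyl-1,3-dioxolan-2-yl)propan-2-yl]cyclohex-3-en-1-yl}propanenitrile (ring configuration as in 8; both epimers at the nitrile α-carbon)
Conditions: KOt-Bu, DME/EtOH, 0 → 30 °C
Reagents that add atoms: none
Why: van Leusen reductive cyanation converts the methyl ketone into the one-carbon-homologated secondary nitrile (future C7–H and C6); the new stereocentre is an inconsequential mixture, and a short, cold reaction should limit epimerisation at the ring carbon next to the ketone.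

**Step 6**
Reactants: 10 ketal nitrile
Product: 11 2-[6-methyl-2-(2-methyl-3-oxobutan-2-yl)cyclohex-3-en-1-yl]propanenitrile
Conditions: PPTS, acetone/H2O (10:1), 55 °C
Reagents that add atoms: water, O
Why: Mild acid-catalysed ketal hydrolysis releases the methyl ketone before the acid-sensitive oxirane is introduced; nitrile, alkene and ring stereocentres are untouched.

**Step 7**
Reactants: 11 keto nitrile
Product: 12 2-[4-methyl-2-(2-methyl-3-oxobutan-2-yl)-7-oxabicyclo[4.1.0]heptan-3-yl]propanenitrile (oxirane trans to the C2 and C3 side chains)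
Conditions: mCPBA (1.05 equiv), NaHCO3, CH2Cl2, 0 °C
Reagents that add atoms: mCPBA, O=C(OO)c1cccc(Cl)c1
Why: Prilezhaev epoxidation should occur on the ring face opposite to the two cis side chains (the allylic tert-alkyl group shields the other face), giving the oxirane trans to the nitrile-bearing chain as backside attack in step 9 requires; alkene epoxidation is much faster than Baeyer–Villiger oxidation of the hindered ketone.

**Step 8**
Reactants: 12 epoxy keto nitrile
Product: 13 2-{4-methyl-2-[2-methyl-3-(triethylsilyloxy)but-3-en-2-yl]-7-oxabicyclo[4.1.0]heptan-3-yl}propanenitrile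
Conditions: LiN(SiMe3)2 (1.1 equiv), Et3SiCl (in situ), THF, −78 °C
Reagents that add atoms: chlorotriethylsilane, CC[Si](Cl)(CC)CC
Why: Kinetic deprotonation of the methyl ketone (its only enolisable position, and more acidic than the nitrile α-hydrogen) with in situ silylation gives the silyl enol ether that masks the C5 nucleophile for the next step.

**Step 9**
Reactants: 13 epoxy nitrile silyl enol ether
Product: 16 6-amino-3,3,7,9-tetramethyl-11-(triethylsilyloxy)tricyclo[5.4.0.0(2,8)]undec-5-en-4-one, via bicyclic nitrile alkoxide 14 (not isolated), via potassium enolate 15 (not isolated)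
Conditions: KN(SiMe3)2 (1.2 equiv), 18-crown-6 (0.2 equiv), THF, −78 → 40 °C; aq. NH4Cl
Reagents that add atoms: none
Why: Proposed new method: KN(SiMe3)2 deprotonates only the nitrile α-carbon (the ketone is masked), and the nitrile-stabilised carbanion at C7 opens the oxirane at C1 in a Stork-type epoxynitrile cyclisation (4-exo-tet, trans-diaxial, inversion at C1) that closes the cyclobutane and leaves an alkoxide on C11; this alkoxide then takes the triethylsilyl group from the enol ether (O-to-O silyl transfer), which releases the methyl ketone enolate only after the epoxide is consumed, and the enolate carbon C5 adds to the now non-enolisable nitrile carbon C6 in a Thorpe–Ziegler-type closure (7-exo-dig) driven by formation of the vinylogous amide. The closest known reaction types are the Stork epoxynitrile cyclisation to cyclobutanes, alkoxide-induced generation of enolates from silyl enol ethers and the Thorpe–Ziegler condensation; their coupling through an anion relay and the closure onto a bicyclo[3.1.1]heptane nitrile are new. C1 is set by backside opening of the epoxide, which a chair transition state allows only at C1 (attack at C11 would need a boat and give a bicyclo[2.2.1] isomer); C7 is set because the small, linear nitrile rather than methyl takes the position next to the bulky C2 substituent, and only this epimer can close the seven-membered ring. The step needs 4-exo over 5-endo epoxide opening and no premature C5 nucleophile, and the silyl mask secures the latter, since a free enolate would attack the epoxide to give a five-membered ring.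

**Step 10**
Reactants: 16 tricyclic enaminone
Product: 18 3,3,7,9-tetramethyl-11-(triethylsilyloxy)tricyclo[5.4.0.0(2,8)]undec-4-en-6-one, via amino allylic alcohol 17 (not isolated)
Conditions: LiAlH4 (3 equiv), THF, 0 → 40 °C; then 1 M HCl, 0 °C, brief
Reagents that add atoms: water, O
Why: Hydride 1,2-reduction of the vinylogous amide carbonyl, then acid-promoted loss of water and hydrolysis of the iminium (an enaminone 1,3-carbonyl transposition, analogous to the Stork–Danheiser sequence), puts the ketone on C6 and the alkene at C4=C5; the product has no new stereocentre.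

**Step 11**
Reactants: 18 tricyclic enone
Product: 19 3,3,7,9-tetramethyl-11-(triethylsilyloxy)tricyclo[5.4.0.0(2,8)]undec-4-en-6-ol (C6 as in the target)
Conditions: (S)-2-methyl-CBS-oxazaborolidine (0.2 equiv), BH3·SMe2, THF, −30 °C; MeOH quench
Reagents that add atoms: none
Why: Corey–Bakshi–Shibata reduction gives reagent-controlled 1,2-reduction: with the fully substituted C7 as the large group and the alkene as the small one, the (S)-catalyst should deliver hydride to the face that gives the required C6 configuration (the (R)-catalyst would be used if the alkene proves to act as the large group).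

**Step 12**
Reactants: 19 allylic alcohol; 20 (2R)-2-methylbutanoic acid
Product: 21 3,3,7,9-tetramethyl-11-(triethylsilyloxy)tricyclo[5.4.0.0(2,8)]undec-4-en-6-yl (2R)-2-methylbutanoate
Conditions: DCC, DMAP (0.2 equiv), CH2Cl2, 0 → 25 °C
Reagents that add atoms: none
Why: Steglich esterification acylates the only free hydroxyl; the acid stereocentre is carried in unchanged (low temperature, catalytic DMAP, to avoid epimerisation).

**Step 13**
Reactants: 21 silyl ether ester
Product: 22 11-hydroxy-3,3,7,9-tetramethyltricyclo[5.4.0.0(2,8)]undec-4-en-6-yl (2R)-2-methylbutanoate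
Conditions: HF·pyridine, pyridine, THF, 0 → 25 °C
Reagents that add atoms: none
Why: Fluoride cleavage of the triethylsilyl ether frees the C11 alcohol; ester and alkene are stable under these conditions.

**Step 14**
Reactants: 22 hydroxy ester
Product: 23 3,3,7,9-tetramethyl-11-oxotricyclo[5.4.0.0(2,8)]undec-4-en-6-yl (2R)-2-methylbutanoate
Conditions: Dess–Martin periodinane, NaHCO3, CH2Cl2, 25 °C
Reagents that add atoms: none
Why: Dess–Martin oxidation converts the secondary alcohol into the C11 ketone under neutral conditions and removes the C11 stereocentre.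

**Step 15**
Reactants: 23 keto ester
Product: 24 3,3,7,9-tetramethyl-11-oxotricyclo[5.4.0.0(2,8)]undeca-4,9-dien-6-yl (2R)-2-methylbutanoate
Conditions: IBX (2.5 equiv), DMSO/fluorobenzene, 70 °C
Reagents that add atoms: none
Why: IBX-mediated α,β-dehydrogenation: the ketone can enolise only towards C10 because C1 is a bridgehead, so the C9=C10 enone should form regiospecifically and the C9 stereocentre disappears.

**Step 16**
Reactants: 24 dienone ester
Product: 25 4,5-epoxy-3,3,7,9-tetramethyl-11-oxotricyclo[5.4.0.0(2,8)]undec-9-en-6-yl (2R)-2-methylbutanoate (oxirane trans to the C6 ester)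
Conditions: mCPBA, NaHCO3, CH2Cl2, 0 → 25 °C
Reagents that add atoms: mCPBA, O=C(OO)c1cccc(Cl)c1
Why: Prilezhaev epoxidation of the only electron-rich alkene (C4=C5) should occur anti to the allylic acyloxy group at C6, the enone being inert to peracid; this sets C4 and the transient C5 configuration.

**Step 17**
Reactants: 25 epoxy ester; 26 angelic acid
Product: 27 4-hydroxy-3,3,7,9-tetramethyl-6-[(2R)-2-methylbutanoyloxy]-11-oxotricyclo[5.4.0.0(2,8)]undec-9-en-5-yl (2Z)-2-methylbut-2-enoate (target)
Conditions: angelic acid (3 equiv), Cs2CO3 (0.2 equiv), DMF, 60 °C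
Reagents that add atoms: none
Why: Carboxylate SN2 opening of the epoxide at C5 (C4 is neopentylic and blocked) with inversion places the angelate cis to the C6 ester and leaves the C4 hydroxyl trans to it; the weakly basic, acid-buffered medium is chosen to limit Z-to-E isomerisation and acyl migration.

**Compound list**
1 | ethyl 2,2-dimethyl-3-oxobutanoate | CCOC(=O)C(C)(C)C(C)=O | starting material
2 | ethylene glycol | OCCO | starting material
3 | ethyl 2-methyl-2-(2-methyl-1,3-dioxolan-2-yl)propanoate | CCOC(=O)C(C)(C)C1(C)OCCO1 | intermediate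
4 | 2-methyl-2-(2-methyl-1,3-dioxolan-2-yl)propanal | O=CC(C)(C)C1(C)OCCO1 | intermediate
5 | diethyl allylphosphonate | C=CCP(=O)(OCC)OCC | starting material
6 | 2-methyl-2-[(3E)-2-methylhexa-3,5-dien-2-yl]-1,3-dioxolane | C=C/C=C/C(C)(C)C1(C)OCCO1 | intermediate
7 | (E)-pent-3-en-2-one | C/C=C/C(C)=O | starting material
8 | 1-{6-methyl-2-[2-(2-methyl-1,3-dioxolan-2-yl)propan-2-yl]cyclohex-3-en-1-yl}ethan-1-one (acetyl cis to the C2 side chain, trans to the C6 methyl; single enantiomer) | CC(=O)[C@H]1[C@H](C)CC=C[C@H]1C(C)(C)C1(C)OCCO1 | intermediate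
9 | p-toluenesulfonylmethyl isocyanide (TosMIC) | [C-]#[N+]CS(=O)(=O)c1ccc(C)cc1 | starting material
10 | 2-{6-methyl-2-[2-(2-methyl-1,3-dioxolan-2-yl)propan-2-yl]cyclohex-3-en-1-yl}propanenitrile (ring as in 8; both epimers at the nitrile α-carbon) | N#CC(C)[C@H]1[C@H](C)CC=C[C@H]1C(C)(C)C1(C)OCCO1 | intermediate
11 | 2-[6-methyl-2-(2-methyl-3-oxobutan-2-yl)cyclohex-3-en-1-yl]propanenitrile | N#CC(C)[C@H]1[C@H](C)CC=C[C@H]1C(C)(C)C(C)=O | intermediate
12 | 2-[4-methyl-2-(2-methyl-3-oxobutan-2-yl)-7-oxabicyclo[4.1.0]heptan-3-yl]propanenitrile (oxirane trans to both side chains) | N#CC(C)[C@H]1[C@H](C)C[C@@H]2O[C@@H]2[C@H]1C(C)(C)C(C)=O | intermediate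
13 | 2-{4-methyl-2-[2-methyl-3-(triethylsilyloxy)but-3-en-2-yl]-7-oxabicyclo[4.1.0]heptan-3-yl}propanenitrile | N#CC(C)[C@H]1[C@H](C)C[C@@H]2O[C@@H]2[C@H]1C(C)(C)C(=C)O[Si](CC)(CC)CC | intermediate
14 | potassium alkoxide of 2-hydroxy-4,6-dimethyl-7-[2-methyl-3-(triethylsilyloxy)but-3-en-2-yl]bicyclo[3.1.1]heptane-6-carbonitrile (nitrile on the side of the C7 chain) | C=C(O[Si](CC)(CC)CC)C(C)(C)[C@@H]1[C@H]2[C@@H]([O-])C[C@@H](C)[C@@H]1[C@@]2(C)C#N.[K+] | intermediate
15 | potassium enolate of 4,6-dimethyl-7-(2-methyl-3-oxobutan-2-yl)-2-(triethylsilyloxy)bicyclo[3.1.1]heptane-6-carbonitrile | C=C([O-])C(C)(C)[C@@H]1[C@H]2[C@@H](O[Si](CC)(CC)CC)C[C@@H](C)[C@@H]1[C@@]2(C)C#N.[K+] | intermediate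
16 | 6-amino-3,3,7,9-tetramethyl-11-(triethylsilyloxy)tricyclo[5.4.0.0(2,8)]undec-5-en-4-one (C1, C2, C7, C8 as in the target) | O=C1C(C)(C)[C@@H]2[C@H]3[C@@H](O[Si](CC)(CC)CC)C[C@@H](C)[C@@H]2[C@@]3(C)C(N)=C1 | intermediate
17 | 6-amino-3,3,7,9-tetramethyl-11-(triethylsilyloxy)tricyclo[5.4.0.0(2,8)]undec-5-en-4-ol (C4 epimers) | OC1C(C)(C)[C@@H]2[C@H]3[C@@H](O[Si](CC)(CC)CC)C[C@@H](C)[C@@H]2[C@@]3(C)C(N)=C1 | intermediate
18 | 3,3,7,9-tetramethyl-11-(triethylsilyloxy)tricyclo[5.4.0.0(2,8)]undec-4-en-6-one | O=C1C=CC(C)(C)[C@@H]2[C@H]3[C@@H](O[Si](CC)(CC)CC)C[C@@H](C)[C@@H]2[C@@]13C | intermediate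
19 | 3,3,7,9-tetramethyl-11-(triethylsilyloxy)tricyclo[5.4.0.0(2,8)]undec-4-en-6-ol (C6 as in the target) | O[C@@H]1C=CC(C)(C)[C@@H]2[C@H]3[C@@H](O[Si](CC)(CC)CC)C[C@@H](C)[C@@H]2[C@@]13C | intermediate
20 | (2R)-2-methylbutanoic acid | CC[C@@H](C)C(=O)O | starting material
21 | 3,3,7,9-tetramethyl-11-(triethylsilyloxy)tricyclo[5.4.0.0(2,8)]undec-4-en-6-yl (2R)-2-methylbutanoate | CC[C@@H](C)C(=O)O[C@@H]1C=CC(C)(C)[C@@H]2[C@H]3[C@@H](O[Si](CC)(CC)CC)C[C@@H](C)[C@@H]2[C@@]13C | intermediate
22 | 11-hydroxy-3,3,7,9-tetramethyltricyclo[5.4.0.0(2,8)]undec-4-en-6-yl (2R)-2-methylbutanoate | CC[C@@H](C)C(=O)O[C@@H]1C=CC(C)(C)[C@@H]2[C@H]3[C@@H](O)C[C@@H](C)[C@@H]2[C@@]13C | intermediate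
23 | 3,3,7,9-tetramethyl-11-oxotricyclo[5.4.0.0(2,8)]undec-4-en-6-yl (2R)-2-methylbutanoate | CC[C@@H](C)C(=O)O[C@@H]1C=CC(C)(C)[C@@H]2[C@H]3C(=O)C[C@@H](C)[C@@H]2[C@@]13C | intermediate
24 | 3,3,7,9-tetramethyl-11-oxotricyclo[5.4.0.0(2,8)]undeca-4,9-dien-6-yl (2R)-2-methylbutanoate | CC[C@@H](C)C(=O)O[C@@H]1C=CC(C)(C)[C@@H]2[C@H]3C(=O)C=C(C)[C@@H]2[C@@]13C | intermediate
25 | 4,5-epoxy-3,3,7,9-tetramethyl-11-oxotricyclo[5.4.0.0(2,8)]undec-9-en-6-yl (2R)-2-methylbutanoate (oxirane trans to the C6 ester) | CC[C@@H](C)C(=O)O[C@@H]1[C@H]2O[C@H]2C(C)(C)[C@@H]3[C@H]4C(=O)C=C(C)[C@@H]3[C@@]14C | intermediate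
26 | angelic acid, (2Z)-2-methylbut-2-enoic acid | C/C=C(/C)C(=O)O | starting material
27 | 4-hydroxy-3,3,7,9-tetramethyl-6-[(2R)-2-methylbutanoyloxy]-11-oxotricyclo[5.4.0.0(2,8)]undec-9-en-5-yl (2Z)-2-methylbut-2-enoate | C/C=C(/C)C(=O)O[C@@H]1[C@@H](O)C(C)(C)[C@@H]2[C@H]3C(=O)C=C(C)[C@@H]2[C@@]3(C)[C@@H]1OC(=O)[C@H](C)CC | target

**Totals**
Total step count: 17. Longest linear sequence: 17 steps (from 1).

**Steps most likely to fail**

Step 9 (proposed new method). The relay may stall after the cyclobutane closure because silyl transfer or enolate addition to the hindered nitrile is slow. The enolate may also be released too early and open the epoxide to a five-membered ring, or the carbanion may open the epoxide at C11. The fallback runs the same bond formations stepwise with known reactions, setting out from 10 and coming back at 16. Epoxidation of 10 with mCPBA gives the ketal-protected epoxy nitrile F1. KN(SiMe3)2 then effects the Stork epoxynitrile cyclisation to the bicyclic hydroxy nitrile F2, which has no enolisable ketone. PPTS in wet acetone removes the ketal to give the hydroxy keto nitrile F3. Et3SiCl with imidazole gives the silyl ether F4. KOt-Bu in THF with heating closes the seven-membered ring by Thorpe–Ziegler-type enolate addition to the nitrile and delivers 16.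

Step 17. Opening of the hindered epoxide may be slow, the angelate may isomerise to the E ester under the carboxylate conditions, and the acyl groups may migrate among O4, O5 and O6. The fallback sets out from 24 and comes back at 27. OsO4 (cat.) with N-methylmorpholine N-oxide dihydroxylates the C4=C5 alkene anti to the C6 ester to give the cis-diol F5. A Mitsunobu esterification (PPh3, diisopropyl azodicarboxylate, angelic acid 26) then acylates the less hindered C5 hydroxyl with inversion, the neopentylic C4 hydroxyl being inert, and gives 27.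

Step 4. Facial and endo selectivity may be poor, or the hindered diene may react sluggishly with the β-substituted enone under catalyst control. The fallback sets out from 6 and comes back at 8. (4R)-4-Benzyl-1,3-oxazolidin-2-one is acylated with crotonyl chloride to the N-crotonoyl imide F6 (the antipodal auxiliary is used if the induction proves opposite). An Et2AlCl-promoted, auxiliary-controlled Diels–Alder reaction with 6 gives the adduct imide F7. Me3Al with MeNH(OMe)·HCl converts it into the Weinreb amide F8, and MeMgBr gives 8.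

**Further compounds**
F1 | step 9 | 2-{4-methyl-2-[2-(2-methyl-1,3-dioxolan-2-yl)propan-2-yl]-7-oxabicyclo[4.1.0]heptan-3-yl}propanenitrile | N#CC(C)[C@H]1[C@H](C)C[C@@H]2O[C@@H]2[C@H]1C(C)(C)C1(C)OCCO1
F2 | step 9 | 2-hydroxy-4,6-dimethyl-7-[2-(2-methyl-1,3-dioxolan-2-yl)propan-2-yl]bicyclo[3.1.1]heptane-6-carbonitrile | CC1(OCCO1)C(C)(C)[C@@H]1[C@H]2[C@@H](O)C[C@@H](C)[C@@H]1[C@@]2(C)C#N
F3 | step 9 | 2-hydroxy-4,6-dimethyl-7-(2-methyl-3-oxobutan-2-yl)bicyclo[3.1.1]heptane-6-carbonitrile | CC(=O)C(C)(C)[C@@H]1[C@H]2[C@@H](O)C[C@@H](C)[C@@H]1[C@@]2(C)C#N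
F4 | step 9 | 4,6-dimethyl-7-(2-methyl-3-oxobutan-2-yl)-2-(triethylsilyloxy)bicyclo[3.1.1]heptane-6-carbonitrile | CC(=O)C(C)(C)[C@@H]1[C@H]2[C@@H](O[Si](CC)(CC)CC)C[C@@H](C)[C@@H]1[C@@]2(C)C#N
F5 | step 17 | 4,5-dihydroxy-3,3,7,9-tetramethyl-11-oxotricyclo[5.4.0.0(2,8)]undec-9-en-6-yl (2R)-2-methylbutanoate (both hydroxyls trans to the C6 ester) | CC[C@@H](C)C(=O)O[C@@H]1[C@@H](O)[C@@H](O)C(C)(C)[C@@H]2[C@H]3C(=O)C=C(C)[C@@H]2[C@@]13C
F6 | step 4 | (4R)-4-benzyl-3-[(2E)-but-2-enoyl]-1,3-oxazolidin-2-one | C/C=C/C(=O)N1C(=O)OC[C@H]1Cc1ccccc1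
F7 | step 4 | (4R)-4-benzyl-3-({6-methyl-2-[2-(2-methyl-1,3-dioxolan-2-yl)propan-2-yl]cyclohex-3-en-1-yl}carbonyl)-1,3-oxazolidin-2-one (ring configuration as in 8) | O=C([C@H]1[C@H](C)CC=C[C@H]1C(C)(C)C1(C)OCCO1)N1C(=O)OC[C@H]1Cc1ccccc1
F8 | step 4 | N-methoxy-N,6-dimethyl-2-[2-(2-methyl-1,3-dioxolan-2-yl)propan-2-yl]cyclohex-3-ene-1-carboxamide (ring configuration as in 8) | CON(C)C(=O)[C@H]1[C@H](C)CC=C[C@H]1C(C)(C)C1(C)OCCO1
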